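## The problem

Target 18 joins an enolised 2-isobutyrylcyclohexane-1,3,5-trione (ring A, C1–C6, C1 the spiro atom) through one spiro carbon to the six-membered ring (ring B) of a trans-hydrindane whose five-membered ring is ring C (C1'–C7a', spiro atom C5'). Ring A carries the acyl-bearing carbon (C3) on one side of the spiro atom and a gem-diprenyl carbon (C5) on the other. Only this difference makes the spiro carbon a stereocentre, so its configuration must come from telling two carbonyl substituents apart. The other four stereocentres are the trans ring-fusion carbons C3a' and C7a' and two methyl-bearing tertiary carbinols, C3' on ring C and C7' on ring B. C7a' can be set by a catalyst; it then controls C3a' (trans), the pair controls C3', and the locked chair of ring B decides the face on which C7' takes up oxygen and which of two geminal carboxyls on C5' is axial. The prenyl double bonds do not survive radical, oxidising or strongly acidic conditions, the tertiary alcohols can dehydrate or add to the prenyl groups under acid, and the β-triketone is acidic and open to retro-Claisen cleavage. The feature that allows a short route is that ring A is a malonyl unit (C2–C1–C6) bridging C3 and C1 of 5-methylhexane-2,4-dione 12. On the chair of ring B its two carboxyls are one equatorial and one axial under a syn-axial methyl group at C7', so they differ in reactivity.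

## Retrosynthesis

**18 ⇒ 17 ⇒ 14 + 15.** The two O–Si bonds of bis-silyl ether 17 and the two C5–CH2 bonds of the gem-diprenyl carbon are cut last, giving trione 14 and prenyl bromide 15. The prenyl groups are introduced last because four electron-rich alkenes would not survive the radical and oxidative steps that build rings B and C. Carrying them in on the diketone partner instead would put a quaternary carbon next to the nucleophilic site of the ring closure. 14 is simpler by ten carbons. The forward reaction must alkylate the one ring A methylene twice at carbon.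

**14 ⇒ 11 + 12.** Ring A is cut at C2–C3 and C5–C6, which gives diketone 12 and the malonic half-ester chloride 11. Cutting at the spiro atom (dialkylation of a preformed trione) would create the spiro centre with nothing to control it. Cutting the C3–acyl bond (late acylation of a spiro trione) would have to choose between C3 and C5, which differ only through remote stereocentres. The chosen cut turns the spiro problem into a difference between an equatorial and an axial carboxyl. 11 lacks ring A altogether. The forward reaction must bond the equatorial carboxyl to C3 of 12 and the axial one to C1 of 12.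

**11 ⇒ 10 ⇒ 9.** The C–Cl bond and one O–CH3 bond are cut: 11 comes from half-acid 10, and 10 from diester 9 by hydrolysis of the equatorial ester alone. This step creates the spiro stereocentre. Differentiation by lactone formation is not available, because neither hydroxyl can reach a carboxyl on the chair. 9 has one stereocentre fewer. The forward reaction needs a reagent sensitive to 1,3-diaxial shielding.

**9 ⇒ 8 ⇒ 7.** The two O–Si bonds and the C7'–O bond are cut, leading to the exocyclic alkene 7. Hydration through a tertiary radical is preferred over a ketone plus methyl nucleophile, which would place the methyl group equatorial, the wrong way round. The forward reaction must deliver oxygen to the equatorial face of C7'.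

**7 ⇒ 6.** The C5'–C6' bond of ring B is cut, giving the monocyclic malonate 6 with its isopropenyl group. An oxidative radical cyclisation needs no leaving group, and the trans arrangement on ring C allows only the six-membered closure. A double alkylation of a malonate would need a neopentyl electrophile. 6 has one ring fewer. The forward reaction must end in an alkene at C7'.

**6 ⇒ 5 ⇒ 1 + 2 + 3.** The C–CH3 bond at the ring C carbinol is cut, leading to ketone 5. The two bonds from ring C to its side chains are cut next, giving cyclopent-2-en-1-one 1, isopropenyl Grignard reagent 2 and methylidenemalonate 3. A three-component coupling uses the regio-defined enolate at once, which a separate alkylation of a 3-substituted cyclopentanone could not do. The forward reactions must set C7a' by catalyst control, C3a' trans to it, and add the methyl group anti to the adjacent side chain.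

## Roads not taken

Alternative 1: The hydrindane is cut at C7'–C7a' and C3a'–C4', so that ring C comes from 1 and the C7' carbinol, with its methyl group and oxygen, from a chiral-pool dioxolanone. In the forward step the lithium enolate of (2R,5R)-2-tert-butyl-5-methyl-1,3-dioxolan-4-one A1 adds 1,4 to 1, and the cyclopentanone enolate is alkylated with benzyl chloromethyl ether A2 to give the trans ketone A3.
- Merits: absolute configuration comes from a cheap chiral-pool building block, not from a catalyst working on an unfavourable enone. The C7' carbinol enters complete, so no face-selective oxygenation of ring B is needed. In both respects this road is safer than the chosen one.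
- Weak points: the tert-butyl group fixes only the enolate face and nothing fixes the enone face, so the C7'/C7a' relationship is left to a weakly biased open transition state. Ring B must then be closed by double alkylation of a malonate at a neopentyl carbon flanked by a protected tertiary carbinol. Reduction of the dioxolanone ring of A3, debenzylation and two activations add about six steps before the diester stage.
- Comparison: against the safer absolute control, the chosen plan reaches diester 8 in four steps and has fallbacks for steps 1 and 4.

Alternative 2: Both tertiary C–O bonds are cut, leading to the oxygen-free diester A4. In the forward step methyl(trifluoromethyl)dioxirane A5 would insert oxygen with retention into the two methyl-bearing C–H bonds to give diol A6, which is the same compound as 8.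
- Merits: no protecting group and no hydration step. Retention copies the C–H configurations into the carbinols. The end game would be unchanged.
- Weak points: A4 has four tertiary C–H bonds, and the ring-fusion ones are no less reactive toward an electrophilic dioxirane. The C7' bond is further deactivated by the geminal diester two bonds away. A4 needs the C7' methyl axial and syn to an axial ester, the less stable epimer, which hydrogenation would not deliver.
- Comparison: it arrives at the compound that the chosen route makes in four steps from 1, so it saves no length and gives up site control.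

Alternative 3: Ring B is cut at C6'–C7'. In the forward step samarium diiodide A7 with hexamethylphosphoramide A8 reduces the methyl ketone of keto acrylate A9 to a ketyl that adds 6-endo to the CH2 terminus of the acrylate, and protonation of the samarium enolate gives hydroxy ester A10.
- Merits: the C–C bond and the carbinol centre form together, and the bulky samarium alkoxide prefers the equatorial position, which places the methyl axial as required. A9 should be available from 1 in about five steps. For C7' this road is probably more reliable than the hydration of the chosen route.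
- Weak points: A10 has one carboxyl on the future spiro carbon, so the second carbonyl must come in by C-acylation of a tertiary ester enolate under a syn-axial methyl group, where O-acylation and proton transfer usually win. The spiro configuration would then rest on the facial selectivity of that step. The cosolvent A8 is carcinogenic.
- Comparison: the chosen plan brings both carboxyls in with the malonate and only has to tell them apart; this is set against the better carbinol control of the alternative.

Key step: step 8

Remarks on the chemistry (assumptions):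
- The antipode of the ferrocenyl diphosphine in step 1 is taken to be the one that gives the (R) configuration at the isopropenyl-bearing carbon; the other antipode is equally available.
- 3 is taken as a purchasable, stabilised reagent that is distilled before use.
- The product of step 3 is written as the exocyclic alkene; any isomer with the double bond in the ring at C7 is carried along, since step 4 turns both into the same tertiary radical.

## Route

Step 1
Reactants: 1 cyclopent-2-en-1-one; 2 (prop-1-en-2-yl)magnesium bromide; 3 dimethyl 2-methylidenepropanedioate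
Product: 5 dimethyl 2-{[(1S,5R)-2-oxo-5-(prop-1-en-2-yl)cyclopentyl]methyl}propanedioate, via bromomagnesium enolate 4 (not isolated)
Conditions: CuBr·SMe2 (5 mol %), (R)-1-[(S)-2-(diphenylphosphino)ferrocenyl]ethyldicyclohexylphosphine (6 mol %), 2 (1.2 equiv), t-BuOMe, −75 °C; then 3 (1.3 equiv), −75 → −40 °C; aq. NH4Cl
Reagents that add atoms: none
Why: Copper-catalysed asymmetric conjugate addition of a Grignard reagent under diphosphine control should set the isopropenyl-bearing carbon (R). The regio-defined magnesium enolate 4 is then trapped by Michael addition to the very electrophilic 3 on the face anti to the isopropenyl group, giving the trans product, which is also the more stable epimer.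

Step 2
Reactants: 5 dimethyl 2-{[(1S,5R)-2-oxo-5-(prop-1-en-2-yl)cyclopentyl]methyl}propanedioate
Product: 6 dimethyl 2-{[(1S,2R,5R)-2-hydroxy-2-methyl-5-(prop-1-en-2-yl)cyclopentyl]methyl}propanedioate
Conditions: MeTi(OiPr)3 (2.5 equiv), THF/Et2O, −30 °C → rt; aq. NH4Cl
Reagents that add atoms: methyltitanium triisopropoxide, C[Ti](OC(C)C)(OC(C)C)OC(C)C
Why: Chemoselective 1,2-addition of a bulky, non-chelating methyltitanium reagent (Reetz-type carbonyl methylation) leaves the esters untouched. The reagent should approach the ketone anti to the adjacent side chain, which places the hydroxyl cis to that chain.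

Step 3
Reactants: 6 dimethyl 2-{[(1S,2R,5R)-2-hydroxy-2-methyl-5-(prop-1-en-2-yl)cyclopentyl]methyl}propanedioate
Product: 7 dimethyl (3R,3aS,7aR)-3-hydroxy-3-methyl-7-methylideneoctahydro-1H-indene-5,5-dicarboxylate (trans-fused)
Conditions: Mn(OAc)3·2H2O (2.2 equiv), Cu(OAc)2·H2O (1 equiv), degassed AcOH, 50 °C
Reagents that add atoms: none
Why: Oxidative free-radical cyclisation with trivalent manganese: the malonyl radical adds 6-endo to the 1,1-disubstituted alkene through a chair, since the 5-exo mode would give a strained trans-bicyclo[3.3.0]octane with a quaternary carbon. Divalent copper oxidises the tertiary radical with loss of a β-hydrogen, mainly from the methyl group.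

Step 4
Reactants: 7 dimethyl (3R,3aS,7aR)-3-hydroxy-3-methyl-7-methylideneoctahydro-1H-indene-5,5-dicarboxylate
Product: 8 dimethyl (3R,3aS,7R,7aR)-3,7-dihydroxy-3,7-dimethyloctahydro-1H-indene-5,5-dicarboxylate (C7 hydroxyl equatorial, C7 methyl axial)
Conditions: Co(acac)2 (20 mol %), PhSiH3 (2.5 equiv), O2 (1 atm), THF/i-PrOH, 0 °C → rt
Reagents that add atoms: dioxygen, O=O
Why: Mukaiyama hydration: hydrogen-atom transfer to the methylene carbon gives the tertiary C7 radical. The axial face of this radical is covered by the axial ester at C5, so dioxygen should be captured on the equatorial face and reduced to the equatorial alcohol.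

Step 5
Reactants: 8 dimethyl (3R,3aS,7R,7aR)-3,7-dihydroxy-3,7-dimethyloctahydro-1H-indene-5,5-dicarboxylate
Product: 9 dimethyl (3R,3aS,7R,7aR)-3,7-dimethyl-3,7-bis[(triethylsilyl)oxy]octahydro-1H-indene-5,5-dicarboxylate
Conditions: TESOTf (3 equiv), 2,6-lutidine (5 equiv), CH2Cl2, −78 → 0 °C
Reagents that add atoms: triethylsilyl trifluoromethanesulfonate, CC[Si](CC)(CC)OS(=O)(=O)C(F)(F)F
Why: Silyl ether formation with a silyl triflate works on tertiary alcohols. The ethers keep both hydroxyls out of the acid chloride, amide base and alkoxide steps and come off with fluoride at the end.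

Step 6
Reactants: 9 dimethyl (3R,3aS,7R,7aR)-3,7-dimethyl-3,7-bis[(triethylsilyl)oxy]octahydro-1H-indene-5,5-dicarboxylate
Product: 10 (3R,3aS,5S,7R,7aR)-5-(methoxycarbonyl)-3,7-dimethyl-3,7-bis[(triethylsilyl)oxy]octahydro-1H-indene-5-carboxylic acid (CO2H equatorial, CO2Me axial)
Conditions: KOH (1.5 equiv), MeOH/THF/H2O, 40 °C; then 0.5 M HCl to pH 4, 0 °C
Reagents that add atoms: potassium hydroxide, [K+].[OH-]
Why: Group-selective saponification: hydroxide addition to an ester carbonyl is sensitive to 1,3-diaxial compression, so the axial ester under the C7 methyl group should stay and the equatorial one react. The carboxylate formed protects the second ester, and this step sets the spiro stereocentre.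

Step 7
Reactants: 10 (3R,3aS,5S,7R,7aR)-5-(methoxycarbonyl)-3,7-dimethyl-3,7-bis[(triethylsilyl)oxy]octahydro-1H-indene-5-carboxylic acid
Product: 11 methyl (3R,3aS,5R,7R,7aR)-5-(carbonochloridoyl)-3,7-dimethyl-3,7-bis[(triethylsilyl)oxy]octahydro-1H-indene-5-carboxylate (COCl equatorial; the descriptor at C5 changes with the priorities, the geometry does not)
Conditions: 1-chloro-N,N,2-trimethylprop-1-en-1-amine (1.3 equiv), CH2Cl2, 0 °C → rt; concentrate
Reagents that add atoms: 1-chloro-N,N,2-trimethylprop-1-en-1-amine, CC(C)=C(Cl)N(C)C
Why: Acid chloride formation with an α-chloroenamine runs under neutral conditions, so the silyl ethers are not exposed to HCl. The carboxyl carbon has no α-hydrogen, so no ketene can form.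

Step 8
Reactants: 11 methyl (3R,3aS,5R,7R,7aR)-5-(carbonochloridoyl)-3,7-dimethyl-3,7-bis[(triethylsilyl)oxy]octahydro-1H-indene-5-carboxylate; 12 5-methylhexane-2,4-dione
Product: 14 (1R,3'R,3a'S,7'R,7a'R)-4-hydroxy-3',7'-dimethyl-3-(2-methylpropanoyl)-3',7'-bis[(triethylsilyl)oxy]-1',2',3',3a',4',6',7',7a'-octahydrospiro[cyclohex-3-ene-1,5'-indene]-2,6-dione, via triacylmethane 13 (not isolated)
Conditions: 12 (1.2 equiv), MgCl2 (1.3 equiv), Et3N (2.5 equiv), THF, 0 °C; 11, 0 °C → rt; then LiN(iPr)2 (6 equiv), −78 → 0 °C; aq. citric acid
Reagents that add atoms: none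
Why: Proposed new method: soft enolisation of 12 by MgCl2/Et3N gives a six-membered magnesium chelate that is acylated at C3 by the acid chloride of 11, and the triacylmethane 13 is at once deprotonated to its own chelate. LiN(iPr)2 then removes a proton from the acetyl methyl group, the only unhindered γ-position (the isobutyryl methine is tertiary and less acidic), and this carbanion attacks the neighbouring axial ester carbonyl, the tetrahedral intermediate losing methoxide. Ring A closes in the 6-exo-trig mode, with the enolate carbon in the ring and the ester C=O outside it. The released methoxide or excess amide deprotonates the new ring CH2 between two carbonyls, so retro-Claisen attack on the non-enolisable spiro β-diketone cannot reverse the closure. The closest known reaction types are the Effenberger cyclisation of malonyl dichlorides with enol derivatives, the MgCl2/amine C-acylation of 1,3-dicarbonyl compounds with acid chlorides, and the Claisen closure of β-diketone dianions on esters to 2-acylcyclohexane-1,3,5-triones; new is their union in one flask on a malonic half-ester chloride whose two carboxyls are told apart. No stereocentre is created: the spiro configuration fixed in step 6 is carried over, because the reactive equatorial carboxyl can only meet the nucleophilic C3 and the axial one only the later carbanion. The selectivities needed are C- over O-acylation (magnesium chelation), acid chloride over ester for the first bond (leaving group and steric access) and methyl over methine deprotonation (kinetic acidity).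

Step 9
Reactants: 14 (1R,3'R,3a'S,7'R,7a'R)-4-hydroxy-3',7'-dimethyl-3-(2-methylpropanoyl)-3',7'-bis[(triethylsilyl)oxy]-1',2',3',3a',4',6',7',7a'-octahydrospiro[cyclohex-3-ene-1,5'-indene]-2,6-dione; 15 1-bromo-3-methylbut-2-ene
Product: 17 (1R,3'R,3a'S,7'R,7a'R)-4-hydroxy-3',7'-dimethyl-5,5-bis(3-methylbut-2-en-1-yl)-3-(2-methylpropanoyl)-3',7'-bis[(triethylsilyl)oxy]-1',2',3',3a',4',6',7',7a'-octahydrospiro[cyclohex-3-ene-1,5'-indene]-2,6-dione, via monoprenyl trione 16 (not isolated)
Conditions: 15 (2.5 equiv), NaOMe (4 equiv), MeOH, 0 °C → rt; aq. NH4Cl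
Reagents that add atoms: none
Why: Twofold C-alkylation of the ring methylene between two carbonyls: beside the triketone anion, methoxide generates the C5 carbanion, the most nucleophilic site, and the protic solvent shields the oxygens. This is the reaction type by which gem-dialkyl carbons are placed on dearomatised acylphloroglucinols; C3 is blocked by the acyl group and C1 is quaternary.

Step 10
Reactants: 17 (1R,3'R,3a'S,7'R,7a'R)-4-hydroxy-3',7'-dimethyl-5,5-bis(3-methylbut-2-en-1-yl)-3-(2-methylpropanoyl)-3',7'-bis[(triethylsilyl)oxy]-1',2',3',3a',4',6',7',7a'-octahydrospiro[cyclohex-3-ene-1,5'-indene]-2,6-dione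
Product: 18 (1R,3'R,3a'S,7'R,7a'R)-3',4,7'-trihydroxy-3',7'-dimethyl-5,5-bis(3-methylbut-2-en-1-yl)-3-(2-methylpropanoyl)-1',2',3',3a',4',6',7',7a'-octahydrospiro[cyclohex-3-ene-1,5'-indene]-2,6-dione
Conditions: HF·pyridine, pyridine, THF, 0 °C → rt
Reagents that add atoms: none
Why: Fluoride-driven desilylation cleaves the two tertiary silyl ethers. The pyridine buffer should keep the medium too weakly acidic for the enol or the alcohols to add to the prenyl double bonds.

## Compound list

1 | cyclopent-2-en-1-one | O=C1CCC=C1 | starting material
2 | (prop-1-en-2-yl)magnesium bromide | CC(=C)[Mg]Br | starting material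
3 | dimethyl 2-methylidenepropanedioate | COC(=O)C(=C)C(=O)OC | starting material
4 | bromomagnesium (3R)-3-(prop-1-en-2-yl)cyclopent-1-en-1-olate | Br[Mg]OC1=C[C@@H](CC1)C(C)=C | intermediate
5 | dimethyl 2-{[(1S,5R)-2-oxo-5-(prop-1-en-2-yl)cyclopentyl]methyl}propanedioate | COC(=O)C(C(=O)OC)C[C@H]1[C@@H](CCC1=O)C(C)=C | intermediate
6 | dimethyl 2-{[(1S,2R,5R)-2-hydroxy-2-methyl-5-(prop-1-en-2-yl)cyclopentyl]methyl}propanedioate | COC(=O)C(C(=O)OC)C[C@H]1[C@@H](CC[C@@]1(C)O)C(C)=C | intermediate
7 | dimethyl (3R,3aS,7aR)-3-hydroxy-3-methyl-7-methylideneoctahydro-1H-indene-5,5-dicarboxylate | COC(=O)C1(C[C@H]2[C@@H](CC[C@@]2(C)O)C(=C)C1)C(=O)OC | intermediate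
8 | dimethyl (3R,3aS,7R,7aR)-3,7-dihydroxy-3,7-dimethyloctahydro-1H-indene-5,5-dicarboxylate | COC(=O)C1(C[C@H]2[C@@H](CC[C@@]2(C)O)[C@](C)(O)C1)C(=O)OC | intermediate
9 | dimethyl (3R,3aS,7R,7aR)-3,7-dimethyl-3,7-bis[(triethylsilyl)oxy]octahydro-1H-indene-5,5-dicarboxylate | COC(=O)C1(C[C@H]2[C@@H](CC[C@@]2(C)O[Si](CC)(CC)CC)[C@](C)(O[Si](CC)(CC)CC)C1)C(=O)OC | intermediate
10 | (3R,3aS,5S,7R,7aR)-5-(methoxycarbonyl)-3,7-dimethyl-3,7-bis[(triethylsilyl)oxy]octahydro-1H-indene-5-carboxylic acid | COC(=O)[C@]1(C[C@H]2[C@@H](CC[C@@]2(C)O[Si](CC)(CC)CC)[C@](C)(O[Si](CC)(CC)CC)C1)C(O)=O | intermediate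
11 | methyl (3R,3aS,5R,7R,7aR)-5-(carbonochloridoyl)-3,7-dimethyl-3,7-bis[(triethylsilyl)oxy]octahydro-1H-indene-5-carboxylate | COC(=O)[C@]1(C[C@H]2[C@@H](CC[C@@]2(C)O[Si](CC)(CC)CC)[C@](C)(O[Si](CC)(CC)CC)C1)C(Cl)=O | intermediate
12 | 5-methylhexane-2,4-dione | CC(=O)CC(=O)C(C)C | starting material
13 | methyl (3R,3aS,5S,7R,7aR)-5-(2-acetyl-4-methyl-3-oxopentanoyl)-3,7-dimethyl-3,7-bis[(triethylsilyl)oxy]octahydro-1H-indene-5-carboxylate (present as its magnesium enolate) | COC(=O)[C@]1(C[C@H]2[C@@H](CC[C@@]2(C)O[Si](CC)(CC)CC)[C@](C)(O[Si](CC)(CC)CC)C1)C(=O)C(C(C)=O)C(=O)C(C)C | intermediate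
14 | (1R,3'R,3a'S,7'R,7a'R)-4-hydroxy-3',7'-dimethyl-3-(2-methylpropanoyl)-3',7'-bis[(triethylsilyl)oxy]-1',2',3',3a',4',6',7',7a'-octahydrospiro[cyclohex-3-ene-1,5'-indene]-2,6-dione | CC(C)C(=O)C1=C(O)CC(=O)[C@]2(C[C@H]3[C@@H](CC[C@@]3(C)O[Si](CC)(CC)CC)[C@](C)(O[Si](CC)(CC)CC)C2)C1=O | intermediate
15 | 1-bromo-3-methylbut-2-ene | CC(C)=CCBr | starting material
16 | (1R,3'R,3a'S,7'R,7a'R)-4-hydroxy-3',7'-dimethyl-5-(3-methylbut-2-en-1-yl)-3-(2-methylpropanoyl)-3',7'-bis[(triethylsilyl)oxy]-1',2',3',3a',4',6',7',7a'-octahydrospiro[cyclohex-3-ene-1,5'-indene]-2,6-dione (C5 not defined) | CC(C)=CCC1C(=O)[C@]2(C[C@H]3[C@@H](CC[C@@]3(C)O[Si](CC)(CC)CC)[C@](C)(O[Si](CC)(CC)CC)C2)C(=O)C(C(=O)C(C)C)=C1O | intermediate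
17 | (1R,3'R,3a'S,7'R,7a'R)-4-hydroxy-3',7'-dimethyl-5,5-bis(3-methylbut-2-en-1-yl)-3-(2-methylpropanoyl)-3',7'-bis[(triethylsilyl)oxy]-1',2',3',3a',4',6',7',7a'-octahydrospiro[cyclohex-3-ene-1,5'-indene]-2,6-dione | CC(C)=CCC1(CC=C(C)C)C(=O)[C@]2(C[C@H]3[C@@H](CC[C@@]3(C)O[Si](CC)(CC)CC)[C@](C)(O[Si](CC)(CC)CC)C2)C(=O)C(C(=O)C(C)C)=C1O | intermediate
18 | (1R,3'R,3a'S,7'R,7a'R)-3',4,7'-trihydroxy-3',7'-dimethyl-5,5-bis(3-methylbut-2-en-1-yl)-3-(2-methylpropanoyl)-1',2',3',3a',4',6',7',7a'-octahydrospiro[cyclohex-3-ene-1,5'-indene]-2,6-dione | CC(C)=CCC1(CC=C(C)C)C(=O)[C@]2(C[C@H]3[C@@H](CC[C@@]3(C)O)[C@](C)(O)C2)C(=O)C(C(=O)C(C)C)=C1O | target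

## Step count and least certain steps

Total: 10 steps. Longest linear sequence: 10 steps from 1 (12 and 15 are bought).

**Step 8 (key step, proposed method).** The closure may stall after the first bond: the methyl carbanion may not form cleanly in the presence of magnesium and ammonium salts, or may attack the shielded axial ester too slowly. O-acylation in the first stage and retro-Claisen loss of an acyl group from the triacylmethane would compete. The fallback uses known reaction types, sets out from 11 and comes back at 14, and keeps the pairing of the equatorial carboxyl with C3 and the axial one with C5. 11 is added to the dianion of prop-2-en-1-yl 3-oxobutanoate (NaH, then n-BuLi, THF, −78 °C), whose terminal carbon is acylated to give the 3,5-dioxo ester F1. NaH in THF at reflux closes ring A by Dieckmann condensation of the carbon between ketone and allyl ester onto the axial methyl ester; this doubly stabilised carbanion can be held under forcing conditions and gives the allyl trione carboxylate F2. The dianion of F2 (LiN(iPr)2, 2.2 equiv) is acylated at its only free ring CH2 with N-methoxy-N,2-dimethylpropanamide to give the acyl trione ester F3. Pd(PPh3)4 with morpholine removes the allyl ester with decarboxylation and gives 14.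

**Step 1.** Enantioface selection may be poor, since five-membered enones and alkenyl Grignard reagents are the less favourable partners of this catalysis, and the malonate enolate formed in the trapping may oligomerise 3. The fallback replaces catalyst control by a sulfinyl auxiliary, sets out from 2 and 3 and comes back at 5. Commercial (S)-2-(4-methylbenzenesulfinyl)cyclopent-2-en-1-one F4 is complexed with ZnBr2 in THF at −78 °C, 2 adds to the face left open by the chelated sulfinyl group, and the sulfinyl-stabilised enolate is trapped with 3 to give the quaternary keto sulfoxide F5. If the sense of addition proves opposite, the antipodal sulfoxide is used. Aluminium amalgam in wet THF cleaves the C–S bond and the α-carbon settles trans, giving 5.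

**Step 4.** Oxygen capture by the planar tertiary radical may show poor facial selectivity; axial capture gives the C7 epimer. The fallback uses a bulky two-electron oxidant, sets out from 7 and comes back at 8. Epoxidation with 3-chloroperbenzoic acid (NaHCO3, CH2Cl2) from the equatorial side gives the spiro-epoxide F6. Sodium phenylselenide (from (PhSe)2 and NaBH4 in EtOH) opens it at the CH2 carbon to give the hydroxy selenide F7. Bu3SnH with azobisisobutyronitrile in toluene at 80 °C replaces selenium by hydrogen and gives 8.

**Step 6.** Group selectivity may be lost through hydrolysis of the axial ester or of both, and the whole spiro assignment rests on this step. The fallback differentiates by hydride, sets out from 9 and comes back at 10. i-Bu2AlH (1.1 equiv, toluene, −78 °C) reduces the accessible equatorial ester to the formyl ester F8, which cannot enolise. Pinnick oxidation (NaClO2, NaH2PO4, 2-methylbut-2-ene, t-BuOH/H2O) gives 10.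

**Step 9.** O-prenylation and an incomplete second alkylation at the increasingly crowded carbon may occur. The fallback uses soft allylation, sets out from 14 and comes back at 17. Pd(PPh3)4 with allyl methyl carbonate (2.5 equiv, THF), a Tsuji–Trost reaction in which O-allyl products revert through the π-allyl complex, gives the gem-diallyl trione F9. Cross-metathesis with 2-methylbut-2-ene and second-generation Grubbs catalyst converts both allyl groups into prenyl groups and gives 17.

## Further compounds

F1 | step 8 | methyl (3R,3aS,5S,7R,7aR)-5-[3,5-dioxo-5-(prop-2-en-1-yloxy)pentanoyl]-3,7-dimethyl-3,7-bis[(triethylsilyl)oxy]octahydro-1H-indene-5-carboxylate | COC(=O)[C@]1(C[C@H]2[C@@H](CC[C@@]2(C)O[Si](CC)(CC)CC)[C@](C)(O[Si](CC)(CC)CC)C1)C(=O)CC(=O)CC(=O)OCC=C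
F2 | step 8 | prop-2-en-1-yl (3'R,3a'S,7'R,7a'R)-3',7'-dimethyl-2,4,6-trioxo-3',7'-bis[(triethylsilyl)oxy]octahydrospiro[cyclohexane-1,5'-indene]-3-carboxylate (ester-bearing carbon next to the carbonyl from the axial ester; spiro centre as in 14) | C=CCOC(=O)C1C(=O)CC(=O)[C@@]2(C[C@H]3[C@@H](CC[C@@]3(C)O[Si](CC)(CC)CC)[C@](C)(O[Si](CC)(CC)CC)C2)C1=O
F3 | step 8 | prop-2-en-1-yl ester of 14 carrying the carboxyl group at C5 of ring A (4-hydroxy-3-(2-methylpropanoyl)-2,6-dioxo spiro trione 5-carboxylate; C5 not defined) | CC(C)C(=O)C1=C(O)C(C(=O)OCC=C)C(=O)[C@]2(C[C@H]3[C@@H](CC[C@@]3(C)O[Si](CC)(CC)CC)[C@](C)(O[Si](CC)(CC)CC)C2)C1=O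
F4 | step 1 | (S)-2-(4-methylbenzenesulfinyl)cyclopent-2-en-1-one | O=C1CCC=C1[S@@](=O)c1ccc(C)cc1
F5 | step 1 | dimethyl 2-{[1-[(S)-4-methylbenzenesulfinyl]-2-oxo-5-(prop-1-en-2-yl)cyclopentyl]methyl}propanedioate (malonylmethyl group trans to isopropenyl) | COC(=O)C(C(=O)OC)C[C@@]1([S@@](=O)c2ccc(C)cc2)[C@@H](CCC1=O)C(C)=C
F6 | step 4 | dimethyl (3R,3aS,7R,7aR)-3-hydroxy-3-methylhexahydrospiro[indene-7,2'-oxirane]-5,5(4H)-dicarboxylate (epoxide oxygen equatorial) | COC(=O)C1(C[C@H]2[C@@H](CC[C@@]2(C)O)[C@]3(OC3)C1)C(=O)OC
F7 | step 4 | dimethyl (3R,3aS,7R,7aR)-3,7-dihydroxy-3-methyl-7-[(phenylselanyl)methyl]octahydro-1H-indene-5,5-dicarboxylate | COC(=O)C1(C[C@H]2[C@@H](CC[C@@]2(C)O)[C@](C[Se]c3ccccc3)(O)C1)C(=O)OC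
F8 | step 6 | methyl (3R,3aS,5S,7R,7aR)-5-formyl-3,7-dimethyl-3,7-bis[(triethylsilyl)oxy]octahydro-1H-indene-5-carboxylate (formyl equatorial) | COC(=O)[C@]1(C[C@H]2[C@@H](CC[C@@]2(C)O[Si](CC)(CC)CC)[C@](C)(O[Si](CC)(CC)CC)C1)C=O
F9 | step 9 | (1R,3'R,3a'S,7'R,7a'R)-4-hydroxy-3',7'-dimethyl-3-(2-methylpropanoyl)-5,5-di(prop-2-en-1-yl)-3',7'-bis[(triethylsilyl)oxy]-1',2',3',3a',4',6',7',7a'-octahydrospiro[cyclohex-3-ene-1,5'-indene]-2,6-dione | C=CCC1(CC=C)C(=O)[C@]2(C[C@H]3[C@@H](CC[C@@]3(C)O[Si](CC)(CC)CC)[C@](C)(O[Si](CC)(CC)CC)C2)C(=O)C(C(=O)C(C)C)=C1O
A1 | alternative 1 | (2R,5R)-2-tert-butyl-5-methyl-1,3-dioxolan-4-one | C[C@H]1O[C@@H](C(C)(C)C)OC1=O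
A2 | alternative 1 | benzyl chloromethyl ether | ClCOCc1ccccc1
A3 | alternative 1 | (2R,3R)-2-[(benzyloxy)methyl]-3-[(2R,5S)-2-tert-butyl-5-methyl-4-oxo-1,3-dioxolan-5-yl]cyclopentan-1-one (trans) | c1ccccc1COC[C@H]3[C@@H](CCC3=O)[C@]4(C)O[C@@H](C(C)(C)C)OC4=O
A4 | alternative 2 | dimethyl (3S,3aR,7S,7aS)-3,7-dimethyloctahydro-1H-indene-5,5-dicarboxylate (trans-fused) | COC(=O)C2(C[C@H]3[C@@H](CC[C@@H]3C)[C@@H](C)C2)C(=O)OC
A5 | alternative 2 | methyl(trifluoromethyl)dioxirane | CC1(OO1)C(F)(F)F
A6 | alternative 2 | dimethyl (3R,3aS,7R,7aR)-3,7-dihydroxy-3,7-dimethyloctahydro-1H-indene-5,5-dicarboxylate (identical with 8) | COC(=O)C2(C[C@H]3[C@@H](CC[C@@]3(C)O)[C@](C)(O)C2)C(=O)OC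
A7 | alternative 3 | samarium diiodide | [Sm+2].[I-].[I-]
A8 | alternative 3 | hexamethylphosphoramide | CN(C)P(=O)(N(C)C)N(C)C
A9 | alternative 3 | methyl 2-{[(1S,2R,5R)-5-acetyl-2-methyl-2-[(triethylsilyl)oxy]cyclopentyl]methyl}prop-2-enoate | COC(=O)C(=C)C[C@H]3[C@@H](CC[C@@]3(C)O[Si](CC)(CC)CC)C(C)=O
A10 | alternative 3 | methyl (3R,3aS,5R,7R,7aR)-7-hydroxy-3,7-dimethyl-3-[(triethylsilyl)oxy]octahydro-1H-indene-5-carboxylate | COC(=O)[C@@H]2C[C@H]3[C@@H](CC[C@@]3(C)O[Si](CC)(CC)CC)[C@](C)(O)C2
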